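**Assumption:** 2‑bromo‑6‑hydroxybenzaldehyde, methyl (S)‑glycidate, dimethyl 2,3‑O‑isopropylidene‑L‑tartrate, (S)‑propylene oxide and but‑3‑enylmagnesium bromide solution are taken as catalogue compounds.

## Retrosynthetic overview

1. Target ⇒ one acidic unmasking of an aryl MOM ether and a diol acetonide. The benzene ring is bought and no ring of the target is formed in the route; the dioxolane comes in with the tartrate.
2. Chain C5=C6 ⇒ E‑selective cross‑metathesis with (S)‑hept‑6‑en‑2‑ol, made from (S)‑propylene oxide.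
3. Aryl–C1(alkenyl) ⇒ Heck mono‑arylation of C2‑symmetric (4S,5S)‑divinyl dioxolane, made from L‑tartrate.
4. Aryl–CH2 ⇒ blue‑light Ni/photoredox cross‑electrophile coupling of the aryl iodide with (S)‑2‑(oxiran‑2‑yl)propan‑2‑ol, made from methyl (S)‑glycidate.
5. Arene ⇒ 2‑bromo‑6‑hydroxybenzaldehyde by para‑iodination and MOM protection.

## Route

Step 1
Reactants: 1 2‑bromo‑6‑hydroxybenzaldehyde
Product: 2 2‑bromo‑6‑hydroxy‑3‑iodobenzaldehyde
Conditions: NIS (1.05 equiv), TFA (10 mol%), MeCN, 0 °C → rt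
Reagents that add atoms: N‑iodosuccinimide, O=C1CCC(=O)N1I
Why: Electrophilic aromatic iodination (SEAr) goes para to the phenol OH, a position that is also meta to CHO, and stops at the mono‑iodide because the product is deactivated.

Step 2
Reactants: 2 2‑bromo‑6‑hydroxy‑3‑iodobenzaldehyde
Product: 3 2‑bromo‑3‑iodo‑6‑(methoxymethoxy)benzaldehyde
Conditions: MOMCl (1.5 equiv), i‑Pr2NEt (2 equiv), CH2Cl2, 0 °C → rt
Reagents that add atoms: chloromethyl methyl ether, COCCl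
Why: O‑alkylation of the phenoxide (MOM protection) masks the acidic, metal‑chelating salicylaldehyde OH for the nickel, palladium and ruthenium steps.

Step 3
Reactants: 4 methyl (2S)‑oxirane‑2‑carboxylate (methyl (S)‑glycidate)
Product: 6 (S)‑2‑(oxiran‑2‑yl)propan‑2‑ol, via epoxy ketone 5 (not isolated)
Conditions: MeMgCl (2.1 equiv), THF, −78 → −40 °C; sat. NH4Cl
Reagents that add atoms: methylmagnesium chloride, C[Mg]Cl
Why: Double Grignard addition to the ester at −78 °C outruns epoxide opening, and the oxirane stereocentre is not enolised, so the bought (S) centre is kept.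

Step 4
Reactants: 3 2‑bromo‑3‑iodo‑6‑(methoxymethoxy)benzaldehyde; 6 (S)‑2‑(oxiran‑2‑yl)propan‑2‑ol (2 equiv)
Product: 8 2‑bromo‑3‑[(2S)‑2,3‑dihydroxy‑3‑methylbutyl]‑6‑(methoxymethoxy)benzaldehyde, via iodohydrin 7 (not isolated)
Conditions: NiBr2·glyme (10 mol%), dtbbpy (12 mol%), 4CzIPN (2 mol%), Et3N·HI (30 mol%), Et3N (3 equiv), DMA, 450 nm LEDs, 25 °C
Reagents that add atoms: none
Why: Proposed new method: a titanium‑free iodide‑relay nickel/organophotoredox cross‑electrophile coupling in which Et3NH+ I− opens epoxide 6 at its CH2 terminus to iodohydrin 7, photogenerated (dtbbpy)Ni(0) inserts into the C–I bond of 3 (much faster than into the C–Br bond, which is flanked on both sides), low‑valent nickel turns 7 into the primary β‑hydroxyalkyl radical, and Ar–Ni(III)–alkyl reductive elimination forms the aryl–CH2 bond, so the C–O stereocentre is never touched and stays (S); the closest known reaction type is the Ni/Ti/photoredox (and thermal Ni/NaI/Mn) reductive arylation of terminal aliphatic epoxides with aryl iodides, which has not been shown without titanium, on a bromo‑iodo‑benzaldehyde, or on an α‑hydroxyalkyl epoxide.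

Step 5
Reactants: 9 dimethyl (4R,5R)‑2,2‑dimethyl‑1,3‑dioxolane‑4,5‑dicarboxylate (dimethyl 2,3‑O‑isopropylidene‑L‑tartrate)
Product: 11 (4S,5S)‑4,5‑diethenyl‑2,2‑dimethyl‑1,3‑dioxolane, via dialdehyde 10 (not isolated)
Conditions: DIBAL‑H (2.05 equiv), toluene, −78 °C; then Ph3P=CH2 (from Ph3PCH3Br/KHMDS, 4 equiv, THF), −78 °C → 40 °C; Rochelle salt; distil
Reagents that add atoms: methyltriphenylphosphonium bromide, C[P+](c1ccccc1)(c1ccccc1)c1ccccc1.[Br-]
Why: One‑pot DIBAL half‑reduction/Wittig methylenation, in which the aluminium hemiacetal releases aldehyde only as the ylide consumes it, limits α‑epimerisation so the trans arrangement bought with L‑tartrate is carried over as (4S,5S).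

Step 6
Reactants: 8 2‑bromo‑3‑[(2S)‑2,3‑dihydroxy‑3‑methylbutyl]‑6‑(methoxymethoxy)benzaldehyde; 11 (4S,5S)‑4,5‑diethenyl‑2,2‑dimethyl‑1,3‑dioxolane (3 equiv)
Product: 12 3‑[(2S)‑2,3‑dihydroxy‑3‑methylbutyl]‑2‑{(E)‑2‑[(4S,5S)‑5‑ethenyl‑2,2‑dimethyl‑1,3‑dioxolan‑4‑yl]ethenyl}‑6‑(methoxymethoxy)benzaldehyde
Conditions: Pd2(dba)3 (2.5 mol%), P(t‑Bu)3·HBF4 (10 mol%), Cy2NMe (1.5 equiv), dioxane, sealed tube, 80 °C
Reagents that add atoms: none
Why: Mizoroki–Heck reaction: oxidative addition into the ortho‑formyl C–Br bond, syn‑insertion at the terminal carbon of one of the two homotopic vinyl groups of 11 and syn‑β‑H elimination toward the benzylic hydrogen give the conjugated E‑styrene without touching a stereocentre, and the weak amine base keeps the side‑chain alcohol from cyclising onto palladium.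

Step 7
Reactants: 13 (S)‑2‑methyloxirane ((S)‑propylene oxide); 14 but‑3‑en‑1‑ylmagnesium bromide
Product: 15 (S)‑hept‑6‑en‑2‑ol
Conditions: CuI (10 mol%), THF, −30 → 0 °C; sat. NH4Cl
Reagents that add atoms: none
Why: Copper‑catalysed SN2 opening of the epoxide at its unsubstituted carbon leaves the (S) carbinol centre untouched.

Step 8
Reactants: 12 Heck product (terminal vinyl); 15 (S)‑hept‑6‑en‑2‑ol (3 equiv)
Product: 16 3‑[(2S)‑2,3‑dihydroxy‑3‑methylbutyl]‑2‑{(E)‑2‑[(4S,5S)‑5‑[(1E,6S)‑6‑hydroxyhept‑1‑en‑1‑yl]‑2,2‑dimethyl‑1,3‑dioxolan‑4‑yl]ethenyl}‑6‑(methoxymethoxy)benzaldehyde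
Conditions: Hoveyda–Grubbs II (5 mol%), CH2Cl2, 40 °C
Reagents that add atoms: none
Why: Olefin cross‑metathesis of a type I terminal alkene with the allylically oxygenated vinyl group gives the thermodynamic E‑alkene, while the hindered, conjugated styrenyl double bond does not take part.

Step 9
Reactants: 16 fully protected precursor
Product: 17 3‑[(2S)‑2,3‑dihydroxy‑3‑methylbutyl]‑6‑hydroxy‑2‑[(1E,3S,4S,5E,10S)‑3,4,10‑trihydroxyundeca‑1,5‑dien‑1‑yl]benzaldehyde (CNP0348098.1)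
Conditions: 2 M aq. HCl/THF (1:3), 35 °C
Reagents that add atoms: none
Why: Acid‑catalysed acetal hydrolysis removes the isopropylidene and methoxymethyl groups in one operation and breaks no C–O bond at a stereocentre.

## Compound list

1 | 2‑bromo‑6‑hydroxybenzaldehyde | O=Cc1c(O)cccc1Br | starting material
2 | 2‑bromo‑6‑hydroxy‑3‑iodobenzaldehyde | O=Cc1c(O)ccc(I)c1Br | intermediate
3 | 2‑bromo‑3‑iodo‑6‑(methoxymethoxy)benzaldehyde | COCOc1ccc(I)c(Br)c1C=O | intermediate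
4 | methyl (2S)‑oxirane‑2‑carboxylate | COC(=O)[C@@H]1CO1 | starting material
5 | (S)‑1‑(oxiran‑2‑yl)ethan‑1‑one (epoxy ketone) | CC(=O)[C@@H]1CO1 | intermediate
6 | (S)‑2‑(oxiran‑2‑yl)propan‑2‑ol | CC(C)(O)[C@@H]1CO1 | intermediate
7 | (3R)‑4‑iodo‑2‑methylbutane‑2,3‑diol (iodohydrin; same spatial arrangement as 6, descriptor changes by CIP priority) | CC(C)(O)[C@@H](O)CI | intermediate
8 | 2‑bromo‑3‑[(2S)‑2,3‑dihydroxy‑3‑methylbutyl]‑6‑(methoxymethoxy)benzaldehyde | COCOc1ccc(C[C@H](O)C(C)(C)O)c(Br)c1C=O | intermediate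
9 | dimethyl (4R,5R)‑2,2‑dimethyl‑1,3‑dioxolane‑4,5‑dicarboxylate | COC(=O)[C@@H]1OC(C)(C)O[C@H]1C(=O)OC | starting material
10 | (4R,5R)‑2,2‑dimethyl‑1,3‑dioxolane‑4,5‑dicarbaldehyde (dialdehyde, held as its aluminium hemiacetal) | O=C[C@@H]1OC(C)(C)O[C@H]1C=O | intermediate
11 | (4S,5S)‑4,5‑diethenyl‑2,2‑dimethyl‑1,3‑dioxolane | C=C[C@@H]1OC(C)(C)O[C@H]1C=C | intermediate
12 | 3‑[(2S)‑2,3‑dihydroxy‑3‑methylbutyl]‑2‑{(E)‑2‑[(4S,5S)‑5‑ethenyl‑2,2‑dimethyl‑1,3‑dioxolan‑4‑yl]ethenyl}‑6‑(methoxymethoxy)benzaldehyde | C=C[C@@H]1OC(C)(C)O[C@H]1/C=C/c1c(C[C@H](O)C(C)(C)O)ccc(OCOC)c1C=O | intermediate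
13 | (S)‑2‑methyloxirane | C[C@H]1CO1 | starting material
14 | but‑3‑en‑1‑ylmagnesium bromide | C=CCC[Mg]Br | starting material
15 | (S)‑hept‑6‑en‑2‑ol | C[C@H](O)CCCC=C | intermediate
16 | 3‑[(2S)‑2,3‑dihydroxy‑3‑methylbutyl]‑2‑{(E)‑2‑[(4S,5S)‑5‑[(1E,6S)‑6‑hydroxyhept‑1‑en‑1‑yl]‑2,2‑dimethyl‑1,3‑dioxolan‑4‑yl]ethenyl}‑6‑(methoxymethoxy)benzaldehyde | C[C@H](O)CCC/C=C/[C@@H]1OC(C)(C)O[C@H]1/C=C/c1c(C[C@H](O)C(C)(C)O)ccc(OCOC)c1C=O | intermediate
17 | 3‑[(2S)‑2,3‑dihydroxy‑3‑methylbutyl]‑6‑hydroxy‑2‑[(1E,3S,4S,5E,10S)‑3,4,10‑trihydroxyundeca‑1,5‑dien‑1‑yl]benzaldehyde | C[C@H](O)CCC/C=C/[C@H](O)[C@@H](O)/C=C/c1c(C[C@H](O)C(C)(C)O)ccc(O)c1C=O | target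

## Step count and risks

Total steps: 9. Longest linear sequence: 6 (steps 1, 2, 4, 6, 8, 9). Steps 3, 5 and 7 each make one fragment.

**Step 4 (the new coupling).** Possible failures are competing insertion into the C–Br bond, nickel‑mediated C–O closure of the product alcohol onto the bromide, photoreduction of the aldehyde, and sluggish iodohydrin formation without a Lewis acid. The fallback uses known chemistry, sets out from 6 (with 3) and comes back at 8. Epoxide 6 is opened with LiI/AcOH in THF and iodohydrin 7 is isolated. It is protected with 2,2‑dimethoxypropane/PPTS as (4R)‑4‑(iodomethyl)‑2,2,5,5‑tetramethyl‑1,3‑dioxolane F1. F1 and aryl iodide 3 are joined by the established thermal nickel‑catalysed reductive cross‑electrophile coupling of an aryl iodide with a primary alkyl iodide (NiI2, dtbbpy, Zn dust, DMPU, rt). This gives 2‑bromo‑6‑(methoxymethoxy)‑3‑{[(4S)‑2,2,5,5‑tetramethyl‑1,3‑dioxolan‑4‑yl]methyl}benzaldehyde F2. Selective acetonide hydrolysis (80% AcOH, 40 °C, aryl MOM ether kept) returns 8.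

**Step 6 (Heck).** Possible failures are slow oxidative addition at the doubly ortho‑substituted bromide, double arylation of 11, β‑H elimination toward the dioxolane C–H, and Pd‑mediated cyclisation of the side‑chain alcohol. The fallback sets out from 11 (with 8) and comes back at 12. Excess 11 undergoes cross‑metathesis with vinylboronic acid pinacol ester (Hoveyda–Grubbs II, CH2Cl2, 40 °C) to give 2‑{(E)‑2‑[(4S,5S)‑5‑ethenyl‑2,2‑dimethyl‑1,3‑dioxolan‑4‑yl]ethenyl}‑4,4,5,5‑tetramethyl‑1,3,2‑dioxaborolane F3. Suzuki–Miyaura coupling of F3 with 8 (Pd(OAc)2/SPhos, aq. K2CO3, THF, 60 °C) fixes the regiochemistry and E geometry in the boronate and gives 12.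

**Step 9 (global deprotection).** The acid strength needed for the aryl MOM ether may ionise the doubly allylic diol or dehydrate the tertiary alcohol. The fallback sets out from 8 and comes back at 17, with the MOM group used only for the nickel step. 8 is treated with aq. HCl/THF at 40 °C, where nothing acid‑sensitive is present yet, to give 2‑bromo‑3‑[(2S)‑2,3‑dihydroxy‑3‑methylbutyl]‑6‑hydroxybenzaldehyde F4. Heck reaction of F4 with 11 under the step 6 conditions gives 3‑[(2S)‑2,3‑dihydroxy‑3‑methylbutyl]‑2‑{(E)‑2‑[(4S,5S)‑5‑ethenyl‑2,2‑dimethyl‑1,3‑dioxolan‑4‑yl]ethenyl}‑6‑hydroxybenzaldehyde F5. Cross‑metathesis of F5 with 15 gives 3‑[(2S)‑2,3‑dihydroxy‑3‑methylbutyl]‑6‑hydroxy‑2‑{(E)‑2‑[(4S,5S)‑5‑[(1E,6S)‑6‑hydroxyhept‑1‑en‑1‑yl]‑2,2‑dimethyl‑1,3‑dioxolan‑4‑yl]ethenyl}benzaldehyde F6. The last step is then only a mild acetonide hydrolysis (AcOH/H2O/THF 3:1:1, 40 °C) to 17.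

## Further compounds

F1 | step 4 | (4R)‑4‑(iodomethyl)‑2,2,5,5‑tetramethyl‑1,3‑dioxolane | CC1(C)OC(C)(C)O[C@H]1CI
F2 | step 4 | 2‑bromo‑6‑(methoxymethoxy)‑3‑{[(4S)‑2,2,5,5‑tetramethyl‑1,3‑dioxolan‑4‑yl]methyl}benzaldehyde | COCOc1ccc(C[C@@H]2OC(C)(C)OC2(C)C)c(Br)c1C=O
F3 | step 6 | 2‑{(E)‑2‑[(4S,5S)‑5‑ethenyl‑2,2‑dimethyl‑1,3‑dioxolan‑4‑yl]ethenyl}‑4,4,5,5‑tetramethyl‑1,3,2‑dioxaborolane | C=C[C@@H]1OC(C)(C)O[C@H]1/C=C/B2OC(C)(C)C(C)(C)O2
F4 | step 9 | 2‑bromo‑3‑[(2S)‑2,3‑dihydroxy‑3‑methylbutyl]‑6‑hydroxybenzaldehyde | O=Cc1c(O)ccc(C[C@H](O)C(C)(C)O)c1Br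
F5 | step 9 | 3‑[(2S)‑2,3‑dihydroxy‑3‑methylbutyl]‑2‑{(E)‑2‑[(4S,5S)‑5‑ethenyl‑2,2‑dimethyl‑1,3‑dioxolan‑4‑yl]ethenyl}‑6‑hydroxybenzaldehyde | C=C[C@@H]1OC(C)(C)O[C@H]1/C=C/c1c(C[C@H](O)C(C)(C)O)ccc(O)c1C=O
F6 | step 9 | 3‑[(2S)‑2,3‑dihydroxy‑3‑methylbutyl]‑6‑hydroxy‑2‑{(E)‑2‑[(4S,5S)‑5‑[(1E,6S)‑6‑hydroxyhept‑1‑en‑1‑yl]‑2,2‑dimethyl‑1,3‑dioxolan‑4‑yl]ethenyl}benzaldehyde | C[C@H](O)CCC/C=C/[C@@H]1OC(C)(C)O[C@H]1/C=C/c1c(C[C@H](O)C(C)(C)O)ccc(O)c1C=O
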